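**Plan**

1. Atom labels: ring A (cyclohexane) has C1(A), the carbinol carbon, and C6(A), the carbon bearing the methylidene. Ring B (1,2-dioxane) has O1, O2, C3(B) (the CH) and C6(B) (quaternary, methyl). Cα is the propanoate CH.
2. Retrosynthetic cuts: the ester back to CH2OH; ring B at O2–C3(B) (SN2) and O1–C6(B) (epoxide opening by H2O2); the chain at Cα–C3(B) (aldol), C4–C5 of ring B (Claisen) and the linker–C6(B) bond (Grignard); ring A at C1(A)–C6(A) (ketone carbon to alkyne carbon).
3. Forward order: acyclic silyl alkynone → ring A by nickel → the two-carbon arm on C1(A) is grown into the open chain of ring B → ring B is closed by peroxide alkylation → deoxygenation, desilylation, oxidation, esterification.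
4. Stereochemistry: C1(A) comes from the chiral phosphine on nickel. Cα and C3(B) come from an Evans syn aldol, with C3(B) inverted in the ring closure. C6(B) comes from a Shi epoxidation followed by invertive opening with H2O2.
5. Enabling feature: in ring A the tertiary carbinol C1 is bonded directly to C6, which carries the exocyclic methylidene. This 2-alkylidenecyclohexanol is what results when a ketone carbon is joined to the inner carbon of a tethered alkyne with cis delivery of hydrogen.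

Key step: step 6

Assumption: the antipode of the P-chiral phosphine that gives the S carbinol in step 6 is fixed by a test reaction, and the L-fructose-derived enantiomer of the Shi ketone (made from L-sorbose) is available.

In names, RA = (1S,6E)-6-{[benzyl(dimethyl)silyl]methylidene}-2,2-dimethyl-1-(triethylsilyloxy)cyclohexyl, bonded through C1(A). The benzyldimethylsilyl group replaces trimethylsilyl on the alkyne so that the silicon can later be removed from the alkene carbon by fluoride instead of acid.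

**Route**

Step 1
Reactants: 1 5-chloropent-1-yne
Product: 2 benzyl(5-chloropent-1-yn-1-yl)dimethylsilane
Conditions: n-BuLi, THF, −78 °C; BnMe2SiCl, −78 → 0 °C
Reagents that add atoms: benzylchlorodimethylsilane, C[Si](C)(Cl)Cc1ccccc1
Why: C-silylation of a lithium acetylide is a standard alkynylsilane synthesis that leaves the primary chloride untouched at low temperature.

Step 2
Reactants: 3 2-methylpropanenitrile; 2 benzyl(5-chloropent-1-yn-1-yl)dimethylsilane
Product: 4 7-[benzyl(dimethyl)silyl]-2,2-dimethylhept-6-ynenitrile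
Conditions: LiN(iPr)2, THF, −78 °C; 2, DMPU, −78 → 25 °C
Reagents that add atoms: none
Why: SN2 alkylation of a metalated nitrile, a very nucleophilic carbanion, by the primary chloride installs the quaternary gem-dimethyl carbon next to the future ketone.

Step 3
Reactants: 4 7-[benzyl(dimethyl)silyl]-2,2-dimethylhept-6-ynenitrile
Product: 6 8-[benzyl(dimethyl)silyl]-3,3-dimethyloct-7-yn-2-one, via ketimine 5 (not isolated)
Conditions: MeLi, Et2O, −78 → 0 °C; 1 M HCl, THF, 25 °C
Reagents that add atoms: methyllithium, [Li]C; water, O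
Why: organolithium addition to a nitrile stops at the N-lithio ketimine, so hydrolysis gives the methyl ketone without over-addition, the nitrile having no α-hydrogen and the alkynylsilane being inert to MeLi in ether at 0 °C.

Step 4
Reactants: 6 8-[benzyl(dimethyl)silyl]-3,3-dimethyloct-7-yn-2-one
Product: 7 9-[benzyl(dimethyl)silyl]-1-hydroxy-4,4-dimethylnon-8-yn-3-one
Conditions: LiN(iPr)2, THF, −78 °C; CH2O (gas), −78 °C
Reagents that add atoms: formaldehyde, C=O
Why: crossed aldol addition of the lithium enolate, which can form only on the methyl side, to monomeric formaldehyde adds the second carbon of the arm.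

Step 5
Reactants: 7 9-[benzyl(dimethyl)silyl]-1-hydroxy-4,4-dimethylnon-8-yn-3-one
Product: 8 9-[benzyl(dimethyl)silyl]-4,4-dimethyl-1-(triethylsilyloxy)non-8-yn-3-one
Conditions: Et3SiCl, imidazole, CH2Cl2, 0 °C
Reagents that add atoms: chlorotriethylsilane, CC[Si](Cl)(CC)CC
Why: silyl ether formation at the primary alcohol blocks retro-aldol and dehydration of the β-hydroxy ketone and gives an ether that mild acid can later remove beside a hindered tertiary silyl ether.

Step 6
Reactants: 8 9-[benzyl(dimethyl)silyl]-4,4-dimethyl-1-(triethylsilyloxy)non-8-yn-3-one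
Product: 9 triethyl[2-(RA)ethoxy]silane
Conditions: Ni(cod)2 (10 mol%), (R)-AntPhos (12 mol%), Et3SiH (3 equiv), 1,4-dioxane, 25 → 50 °C
Reagents that add atoms: triethylsilane, CC[SiH](CC)CC
Why: Zerovalent nickel bearing the P-chiral phosphine binds the silylalkyne and the ketone of 8 and undergoes oxidative cyclisation to an oxanickelacyclopentene, which forms the C1–C6 bond of ring A; σ-bond metathesis of the Ni–O bond with Et3SiH and C–H reductive elimination then release the triethylsilyl ether with hydrogen cis to C1 (the E-vinylsilane) and return the catalyst. The closest known reaction type is the nickel-catalysed enantioselective reductive cyclisation of alkynones with silanes under P-chiral monophosphine control, which gives silyl ethers of tertiary allylic alcohols. Ring A closes in the 6-exo-dig mode with the alkene necessarily exocyclic, and the gem-dimethyl group next to the carbonyl favours the folded reactive conformation. The new stereocentre C1(A) is set by the ligand, which selects the ketone enantioface during oxidative cyclisation, and the S carbinol is required. Regiochemistry is fixed by the tether (bond formation at the alkyne carbon remote from silicon), and the silyl cap suppresses alkyne oligomerisation while the hindered neopentyl ketone reacts.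

Step 7
Reactants: 9 triethyl[2-(RA)ethoxy]silane
Product: 10 2-(RA)ethan-1-ol
Conditions: PPTS, MeOH/CH2Cl2, 0 °C
Reagents that add atoms: none
Why: acid-catalysed methanolysis of silyl ethers is strongly slowed by steric hindrance, so the primary triethylsilyl ether is cleaved while the neopentyl-like tertiary one at C1(A) and the vinylsilane remain.

Step 8
Reactants: 10 2-(RA)ethan-1-ol
Product: 11 2-(RA)acetaldehyde
Conditions: Dess–Martin periodinane, CH2Cl2, 0 → 25 °C
Reagents that add atoms: none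
Why: Dess–Martin oxidation under near-neutral conditions gives the β-silyloxy aldehyde without β-elimination.

Step 9
Reactants: 11 2-(RA)acetaldehyde
Product: 12 2-methyl-4-(RA)but-1-en-3-ol (both C3 epimers)
Conditions: CH2=C(CH3)MgBr, THF, −78 °C, cold quench
Reagents that add atoms: isopropenylmagnesium bromide, C=C(C)[Mg]Br
Why: Grignard 1,2-addition to the aldehyde gives the isopropenyl carbinol, whose configuration is irrelevant because the carbinol carbon becomes sp2 in the next step, and the cold quench prevents silyl transfer to the new alkoxide.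

Step 10
Reactants: 12 2-methyl-4-(RA)but-1-en-3-ol
Product: 14 ethyl (4E)-4-methyl-6-(RA)hex-4-enoate, via ketene acetal 13 (not isolated)
Conditions: MeC(OEt)3, EtCO2H (cat.), 140 °C, ethanol distilled off
Reagents that add atoms: triethyl orthoacetate, CC(OCC)(OCC)OCC
Why: in the Johnson–Claisen rearrangement, orthoester exchange and loss of ethanol give the ketene acetal, whose chair [3,3] shift with the carbinol substituent equatorial forms the C4–C5 bond of the ring B chain and the E trisubstituted alkene, while the silyl ether keeps the tertiary oxygen at C1(A) out of the exchange.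

Step 11
Reactants: 14 ethyl (4E)-4-methyl-6-(RA)hex-4-enoate
Product: 15 (4E)-4-methyl-6-(RA)hex-4-enal
Conditions: iBu2AlH, CH2Cl2, −78 °C
Reagents that add atoms: none
Why: partial ester reduction with iBu2AlH at low temperature stops at the aluminium hemiacetal and gives the aldehyde on work-up.

Step 12
Reactants: 15 (4E)-4-methyl-6-(RA)hex-4-enal; 16 (4S)-4-benzyl-3-propanoyl-1,3-oxazolidin-2-one
Product: 17 (4S)-4-benzyl-3-[(2S,3R,6E)-3-hydroxy-2,6-dimethyl-8-(RA)oct-6-enoyl]-1,3-oxazolidin-2-one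
Conditions: Bu2BOTf, iPr2NEt, CH2Cl2, −78 → 0 °C; then H2O2, MeOH, pH 7 buffer, 0 °C
Reagents that add atoms: none
Why: in the Evans syn aldol the Z boron enolate of 16 reacts through a chair Zimmerman–Traxler transition state on the face away from the benzyl group, setting Cα as S and the carbinol C3(B) as R, the latter deliberately opposite to the target so that ring closure can invert it.

Step 13
Reactants: 17 (4S)-4-benzyl-3-[(2S,3R,6E)-3-hydroxy-2,6-dimethyl-8-(RA)oct-6-enoyl]-1,3-oxazolidin-2-one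
Product: 18 (2R,3R,6E)-2,6-dimethyl-8-(RA)oct-6-ene-1,3-diol
Conditions: LiBH4, THF, 0 °C
Reagents that add atoms: none
Why: reductive cleavage of the N-acyloxazolidinone with LiBH4 gives the primary alcohol and returns the auxiliary, and taking the carboxyl carbon to the alcohol level means the later sulfonate is not β to an enolisable carbonyl (no E1cB).

Step 14
Reactants: 18 (2R,3R,6E)-2,6-dimethyl-8-(RA)oct-6-ene-1,3-diol
Product: 19 (2R,3R,6E)-1-[tert-butyl(dimethyl)silyl]oxy-2,6-dimethyl-8-(RA)oct-6-en-3-ol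
Conditions: t-BuMe2SiCl, imidazole, CH2Cl2, −20 → 0 °C
Reagents that add atoms: tert-butylchlorodimethylsilane, CC(C)(C)[Si](C)(C)Cl
Why: silylation with a bulky silyl chloride selects the primary over the secondary hydroxyl on steric grounds.

Step 15
Reactants: 19 (2R,3R,6E)-1-[tert-butyl(dimethyl)silyl]oxy-2,6-dimethyl-8-(RA)oct-6-en-3-ol
Product: 20 (2R,3R,6E)-1-[tert-butyl(dimethyl)silyl]oxy-2,6-dimethyl-8-(RA)oct-6-en-3-yl methanesulfonate
Conditions: MsCl, Et3N, CH2Cl2, −10 °C
Reagents that add atoms: methanesulfonyl chloride, CS(=O)(=O)Cl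
Why: sulfonylation of the secondary alcohol proceeds with retention and turns C3(B) into the electrophile for ring closure.

Step 16
Reactants: 20 (2R,3R,6E)-1-[tert-butyl(dimethyl)silyl]oxy-2,6-dimethyl-8-(RA)oct-6-en-3-yl methanesulfonate
Product: 21 (2R,3R)-1-[tert-butyl(dimethyl)silyl]oxy-2-methyl-5-{(2S,3S)-2-methyl-3-[(RA)methyl]oxiran-2-yl}pentan-3-yl methanesulfonate
Conditions: L-fructose-derived Shi ketone (30 mol%), KHSO5 (as 2KHSO5·KHSO4·K2SO4), K2CO3, Bu4NHSO4 (cat.), MeCN/CH2(OMe)2/aq. Na2B4O7, 0 °C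
Reagents that add atoms: potassium peroxymonosulfate, [K+].[O-]S(=O)(=O)OO
Why: in the Shi asymmetric epoxidation the chiral dioxirane transfers oxygen through a spiro transition state to one face of the E trisubstituted alkene, the L-series ketone giving the 2S,3S oxirane, and the unhindered chain alkene should react ahead of the crowded vinylsilane of ring A.

Step 17
Reactants: 21 (2R,3R)-1-[tert-butyl(dimethyl)silyl]oxy-2-methyl-5-{(2S,3S)-2-methyl-3-[(RA)methyl]oxiran-2-yl}pentan-3-yl methanesulfonate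
Product: 22 (2R,3R,6R,7S)-1-[tert-butyl(dimethyl)silyl]oxy-6-hydroperoxy-7-hydroxy-2,6-dimethyl-8-(RA)octan-3-yl methanesulfonate
Conditions: H2O2 (anhydrous, in Et2O), H3PMo12O40 (3 mol%), 0 → 25 °C
Reagents that add atoms: hydrogen peroxide, OO
Why: acid-catalysed perhydrolysis of a trisubstituted epoxide opens the activated oxirane at the more substituted carbon with inversion (borderline SN2), which sets C6(B) as R in the tertiary hydroperoxide and leaves a hydroxyl on the adjacent linker carbon.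

Step 18
Reactants: 22 (2R,3R,6R,7S)-1-[tert-butyl(dimethyl)silyl]oxy-6-hydroperoxy-7-hydroxy-2,6-dimethyl-8-(RA)octan-3-yl methanesulfonate
Product: 23 (1S)-1-[(3R,6S)-6-{(2R)-1-[tert-butyl(dimethyl)silyl]oxypropan-2-yl}-3-methyl-1,2-dioxan-3-yl]-2-(RA)ethan-1-ol
Conditions: KOtBu (1.05 equiv), 18-crown-6, THF, 0 °C
Reagents that add atoms: none
Why: intramolecular SN2 alkylation of the peroxide anion (6-exo-tet) displaces the mesylate with inversion, setting C3(B) as S and closing ring B, and one equivalent of base ionises only the hydroperoxide, which is far more acidic and nucleophilic than the neighbouring alcohol.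

Step 19
Reactants: 23 (1S)-1-[(3R,6S)-6-{(2R)-1-[tert-butyl(dimethyl)silyl]oxypropan-2-yl}-3-methyl-1,2-dioxan-3-yl]-2-(RA)ethan-1-ol
Product: 24 O-{(1S)-1-[(3R,6S)-6-{(2R)-1-[tert-butyl(dimethyl)silyl]oxypropan-2-yl}-3-methyl-1,2-dioxan-3-yl]-2-(RA)ethyl} O-phenyl carbonothioate
Conditions: PhOC(S)Cl, pyridine, DMAP, CH2Cl2, 25 °C
Reagents that add atoms: O-phenyl chlorothionoformate, S=C(Cl)Oc1ccccc1
Why: thionocarbonate formation at the secondary alcohol prepares it for radical deoxygenation under conditions that leave the dialkyl peroxide alone.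

Step 20
Reactants: 24 O-{(1S)-1-[(3R,6S)-6-{(2R)-1-[tert-butyl(dimethyl)silyl]oxypropan-2-yl}-3-methyl-1,2-dioxan-3-yl]-2-(RA)ethyl} O-phenyl carbonothioate
Product: 25 tert-butyl{(2R)-2-[(3S,6R)-6-methyl-6-[2-(RA)ethyl]-1,2-dioxan-3-yl]propoxy}dimethylsilane
Conditions: Bu3SnH (10 equiv, about 2 M), Et3B, air, PhMe, 0 → 25 °C
Reagents that add atoms: none
Why: in the Barton–McCombie deoxygenation, stannyl radical addition to the thiocarbonyl and β-scission give the linker radical, which a high concentration of Bu3SnH at room temperature should trap before it can attack the O–O bond, and no stereocentre is touched.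

Step 21
Reactants: 25 tert-butyl{(2R)-2-[(3S,6R)-6-methyl-6-[2-(RA)ethyl]-1,2-dioxan-3-yl]propoxy}dimethylsilane
Product: 26 (2R)-2-[(3S,6R)-6-{2-[(1S)-1-hydroxy-2,2-dimethyl-6-methylidenecyclohexyl]ethyl}-6-methyl-1,2-dioxan-3-yl]propan-1-ol
Conditions: Bu4NF, THF, 0 → 40 °C
Reagents that add atoms: none
Why: fluoride cleaves both silyl ethers and, after the benzyl group has left silicon, protodesilylates the alkenyl–silicon bond (fluoride-induced protodesilylation), unveiling the methylidene and both alcohols without acid.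

Step 22
Reactants: 26 (2R)-2-[(3S,6R)-6-{2-[(1S)-1-hydroxy-2,2-dimethyl-6-methylidenecyclohexyl]ethyl}-6-methyl-1,2-dioxan-3-yl]propan-1-ol
Product: 28 (2S)-2-[(3S,6R)-6-{2-[(1S)-1-hydroxy-2,2-dimethyl-6-methylidenecyclohexyl]ethyl}-6-methyl-1,2-dioxan-3-yl]propanoic acid, via aldehyde 27 (not isolated)
Conditions: TEMPO (20 mol%), PhI(OAc)2, MeCN/H2O, 25 °C
Reagents that add atoms: water, O
Why: oxoammonium (TEMPO) oxidation in aqueous acetonitrile takes the primary alcohol through the aldehyde hydrate to the acid, leaves the tertiary alcohol, alkene and peroxide alone and, being non-basic, should not epimerise Cα.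

Step 23
Reactants: 28 (2S)-2-[(3S,6R)-6-{2-[(1S)-1-hydroxy-2,2-dimethyl-6-methylidenecyclohexyl]ethyl}-6-methyl-1,2-dioxan-3-yl]propanoic acid
Product: 29 methyl (2S)-2-[(3S,6R)-6-{2-[(1S)-1-hydroxy-2,2-dimethyl-6-methylidenecyclohexyl]ethyl}-6-methyl-1,2-dioxan-3-yl]propanoate
Conditions: Me3SiCHN2, PhMe/MeOH, 0 °C
Reagents that add atoms: (trimethylsilyl)diazomethane, C[Si](C)(C)C=[N+]=[N-]
Why: esterification of the carboxylic acid with a diazoalkane in methanol is neutral and selective for the acid.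

**Compound list**

1 | 5-chloropent-1-yne | C#CCCCCl | starting material
2 | benzyl(5-chloropent-1-yn-1-yl)dimethylsilane | ClCCCC#C[Si](C)(C)Cc1ccccc1 | intermediate
3 | 2-methylpropanenitrile | CC(C)C#N | starting material
4 | 7-[benzyl(dimethyl)silyl]-2,2-dimethylhept-6-ynenitrile | N#CC(C)(C)CCCC#C[Si](C)(C)Cc1ccccc1 | intermediate
5 | 8-[benzyl(dimethyl)silyl]-3,3-dimethyloct-7-yn-2-imine (not isolated) | CC(=N)C(C)(C)CCCC#C[Si](C)(C)Cc1ccccc1 | intermediate
6 | 8-[benzyl(dimethyl)silyl]-3,3-dimethyloct-7-yn-2-one | CC(=O)C(C)(C)CCCC#C[Si](C)(C)Cc1ccccc1 | intermediate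
7 | 9-[benzyl(dimethyl)silyl]-1-hydroxy-4,4-dimethylnon-8-yn-3-one | OCCC(=O)C(C)(C)CCCC#C[Si](C)(C)Cc1ccccc1 | intermediate
8 | 9-[benzyl(dimethyl)silyl]-4,4-dimethyl-1-(triethylsilyloxy)non-8-yn-3-one | CC[Si](CC)(CC)OCCC(=O)C(C)(C)CCCC#C[Si](C)(C)Cc1ccccc1 | intermediate
9 | triethyl[2-(RA)ethoxy]silane | C[Si](C)(Cc1ccccc1)/C=C1\CCCC(C)(C)[C@@]1(O[Si](CC)(CC)CC)CCO[Si](CC)(CC)CC | intermediate
10 | 2-(RA)ethan-1-ol | C[Si](C)(Cc1ccccc1)/C=C1\CCCC(C)(C)[C@@]1(O[Si](CC)(CC)CC)CCO | intermediate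
11 | 2-(RA)acetaldehyde | C[Si](C)(Cc1ccccc1)/C=C1\CCCC(C)(C)[C@@]1(O[Si](CC)(CC)CC)CC=O | intermediate
12 | 2-methyl-4-(RA)but-1-en-3-ol, both C3 epimers | C[Si](C)(Cc1ccccc1)/C=C1\CCCC(C)(C)[C@@]1(O[Si](CC)(CC)CC)CC(O)C(C)=C | intermediate
13 | 3-[(1-ethoxyethenyl)oxy]-2-methyl-4-(RA)but-1-ene (not isolated) | C[Si](C)(Cc1ccccc1)/C=C1\CCCC(C)(C)[C@@]1(O[Si](CC)(CC)CC)CC(OC(=C)OCC)C(C)=C | intermediate
14 | ethyl (4E)-4-methyl-6-(RA)hex-4-enoate | C[Si](C)(Cc1ccccc1)/C=C1\CCCC(C)(C)[C@@]1(O[Si](CC)(CC)CC)C/C=C(\C)CCC(=O)OCC | intermediate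
15 | (4E)-4-methyl-6-(RA)hex-4-enal | C[Si](C)(Cc1ccccc1)/C=C1\CCCC(C)(C)[C@@]1(O[Si](CC)(CC)CC)C/C=C(\C)CCC=O | intermediate
16 | (4S)-4-benzyl-3-propanoyl-1,3-oxazolidin-2-one | CCC(=O)N1C(=O)OC[C@@H]1Cc1ccccc1 | starting material
17 | (4S)-4-benzyl-3-[(2S,3R,6E)-3-hydroxy-2,6-dimethyl-8-(RA)oct-6-enoyl]-1,3-oxazolidin-2-one | C[Si](C)(Cc1ccccc1)/C=C1\CCCC(C)(C)[C@@]1(O[Si](CC)(CC)CC)C/C=C(\C)CC[C@H]([C@H](C)C(=O)N1C(=O)OC[C@@H]1Cc1ccccc1)O | intermediate
18 | (2R,3R,6E)-2,6-dimethyl-8-(RA)oct-6-ene-1,3-diol | C[Si](C)(Cc1ccccc1)/C=C1\CCCC(C)(C)[C@@]1(O[Si](CC)(CC)CC)C/C=C(\C)CC[C@H]([C@H](C)CO)O | intermediate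
19 | (2R,3R,6E)-1-[tert-butyl(dimethyl)silyl]oxy-2,6-dimethyl-8-(RA)oct-6-en-3-ol | C[Si](C)(Cc1ccccc1)/C=C1\CCCC(C)(C)[C@@]1(O[Si](CC)(CC)CC)C/C=C(\C)CC[C@H]([C@H](C)CO[Si](C)(C)C(C)(C)C)O | intermediate
20 | (2R,3R,6E)-1-[tert-butyl(dimethyl)silyl]oxy-2,6-dimethyl-8-(RA)oct-6-en-3-yl methanesulfonate | C[Si](C)(Cc1ccccc1)/C=C1\CCCC(C)(C)[C@@]1(O[Si](CC)(CC)CC)C/C=C(\C)CC[C@H]([C@H](C)CO[Si](C)(C)C(C)(C)C)OS(C)(=O)=O | intermediate
21 | (2R,3R)-1-[tert-butyl(dimethyl)silyl]oxy-2-methyl-5-{(2S,3S)-2-methyl-3-[(RA)methyl]oxiran-2-yl}pentan-3-yl methanesulfonate | C[Si](C)(Cc1ccccc1)/C=C1\CCCC(C)(C)[C@@]1(O[Si](CC)(CC)CC)C[C@@H]1O[C@@]1(C)CC[C@H]([C@H](C)CO[Si](C)(C)C(C)(C)C)OS(C)(=O)=O | intermediate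
22 | (2R,3R,6R,7S)-1-[tert-butyl(dimethyl)silyl]oxy-6-hydroperoxy-7-hydroxy-2,6-dimethyl-8-(RA)octan-3-yl methanesulfonate | C[Si](C)(Cc1ccccc1)/C=C1\CCCC(C)(C)[C@@]1(O[Si](CC)(CC)CC)C[C@H](O)[C@@](OO)(C)CC[C@H]([C@H](C)CO[Si](C)(C)C(C)(C)C)OS(C)(=O)=O | intermediate
23 | (1S)-1-[(3R,6S)-6-{(2R)-1-[tert-butyl(dimethyl)silyl]oxypropan-2-yl}-3-methyl-1,2-dioxan-3-yl]-2-(RA)ethan-1-ol | C[Si](C)(Cc1ccccc1)/C=C1\CCCC(C)(C)[C@@]1(O[Si](CC)(CC)CC)C[C@H](O)[C@@]1(C)CC[C@@H]([C@H](C)CO[Si](C)(C)C(C)(C)C)OO1 | intermediate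
24 | O-{(1S)-1-[(3R,6S)-6-{(2R)-1-[tert-butyl(dimethyl)silyl]oxypropan-2-yl}-3-methyl-1,2-dioxan-3-yl]-2-(RA)ethyl} O-phenyl carbonothioate | C[Si](C)(Cc1ccccc1)/C=C1\CCCC(C)(C)[C@@]1(O[Si](CC)(CC)CC)C[C@H](OC(=S)Oc1ccccc1)[C@@]1(C)CC[C@@H]([C@H](C)CO[Si](C)(C)C(C)(C)C)OO1 | intermediate
25 | tert-butyl{(2R)-2-[(3S,6R)-6-methyl-6-[2-(RA)ethyl]-1,2-dioxan-3-yl]propoxy}dimethylsilane | C[Si](C)(Cc1ccccc1)/C=C1\CCCC(C)(C)[C@@]1(O[Si](CC)(CC)CC)CC[C@@]1(C)CC[C@@H]([C@H](C)CO[Si](C)(C)C(C)(C)C)OO1 | intermediate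
26 | (2R)-2-[(3S,6R)-6-{2-[(1S)-1-hydroxy-2,2-dimethyl-6-methylidenecyclohexyl]ethyl}-6-methyl-1,2-dioxan-3-yl]propan-1-ol | C=C1CCCC(C)(C)[C@@]1(O)CC[C@@]1(C)CC[C@@H]([C@H](C)CO)OO1 | intermediate
27 | (2S)-2-[(3S,6R)-6-{2-[(1S)-1-hydroxy-2,2-dimethyl-6-methylidenecyclohexyl]ethyl}-6-methyl-1,2-dioxan-3-yl]propanal (not isolated) | C=C1CCCC(C)(C)[C@@]1(O)CC[C@@]1(C)CC[C@@H]([C@H](C)C=O)OO1 | intermediate
28 | (2S)-2-[(3S,6R)-6-{2-[(1S)-1-hydroxy-2,2-dimethyl-6-methylidenecyclohexyl]ethyl}-6-methyl-1,2-dioxan-3-yl]propanoic acid | C=C1CCCC(C)(C)[C@@]1(O)CC[C@@]1(C)CC[C@@H]([C@H](C)C(=O)O)OO1 | intermediate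
29 | methyl (2S)-2-[(3S,6R)-6-{2-[(1S)-1-hydroxy-2,2-dimethyl-6-methylidenecyclohexyl]ethyl}-6-methyl-1,2-dioxan-3-yl]propanoate | C=C1CCCC(C)(C)[C@@]1(O)CC[C@@]1(C)CC[C@@H]([C@H](C)C(=O)OC)OO1 | target

**Step count and risks**

Total: 23 steps. Longest linear sequence: 23 steps, from 5-chloropent-1-yne 1; compounds 3 and 16 are bought.

Step 6. The oxidative cyclisation may stall at the neopentyl ketone, letting ketone hydrosilylation or alkyne oligomerisation take over, or the ligand may discriminate the ketone faces poorly. The fallback sets out from 8 and comes back at 9. Compound 8 is treated with the low-valent titanium reagent made from Ti(OiPr)4 and two equivalents of iPrMgCl (Et2O, −78 → −30 °C). The alkyne–titanium complex adds to the ketone through an oxatitanacyclopentene, again at the alkyne carbon remote from silicon and syn, and hydrolysis should give the racemic tertiary alcohol (6E)-6-{[benzyl(dimethyl)silyl]methylidene}-2,2-dimethyl-1-[2-(triethylsilyloxy)ethyl]cyclohexan-1-ol F1. Preparative chromatography on a chiral stationary phase separates the enantiomers and gives the 1S alcohol F2. Et3SiOTf and 2,6-lutidine (CH2Cl2, −78 °C) then silylate the tertiary hydroxyl to give 9. Stereocontrol at C1(A) thus changes from catalysis to resolution.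

Step 17. The acid catalyst may ionise the tertiary allylic silyl ether of ring A or protonate the vinylsilane, and opening at C6(B) may take on carbocation character so that configuration is partly lost. The fallback sets out from 21 and comes back at 23; it reverses the order in which the two C–O bonds of ring B are made and replaces steps 17 and 18. The mesylate of 21 is displaced by hydroperoxide anion (H2O2, CsOH·H2O, DMF, 0 °C; SN2 with inversion at C3(B)) to give the secondary hydroperoxide tert-butyl{[(2R,3S)-3-hydroperoxy-2-methyl-5-{(2S,3S)-2-methyl-3-[(RA)methyl]oxiran-2-yl}pentyl]oxy}dimethylsilane F3. A trace of camphorsulfonic acid in CH2Cl2 at 0 °C then lets the tethered hydroperoxide open the oxirane at its tertiary carbon (6-exo, inversion at C6(B)), which gives 23 directly. Delivery of the peroxide is intramolecular, so external nucleophiles and ionisation compete less.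

Step 20. The linker radical sits β to the peroxide and may attack the O–O bond (epoxide formation with ring opening) faster than it takes hydrogen, and the hindered alcohol may resist acylation in step 19. The fallback sets out from 20 and comes back at 25; it never places oxygen on the linker and replaces steps 16 to 20. Mukaiyama–Isayama hydroperoxysilylation of 20 (Co(thd)2 with thd = 2,2,6,6-tetramethylheptane-3,5-dionate, O2, Et3SiH, ClCH2CH2Cl, 25 °C) adds hydrogen to the CH end of the chain alkene and traps the tertiary radical with oxygen. This gives the silyl peroxide (2R,3R)-1-[tert-butyl(dimethyl)silyl]oxy-2,6-dimethyl-8-(RA)-6-(triethylsilylperoxy)octan-3-yl methanesulfonate F4 as both C6 epimers; the crowded vinylsilane of ring A is expected to react more slowly. K2CO3 in MeOH at 0 °C frees the hydroperoxide (2R,3R)-1-[tert-butyl(dimethyl)silyl]oxy-6-hydroperoxy-2,6-dimethyl-8-(RA)octan-3-yl methanesulfonate F5. KOtBu/18-crown-6, as in step 18, closes ring B to 25 together with its C6(B) epimer tert-butyl{(2R)-2-[(3S,6S)-6-methyl-6-[2-(RA)ethyl]-1,2-dioxan-3-yl]propoxy}dimethylsilane F6. Chromatography removes F6 and 25 re-enters at step 21. Control at C6(B) is given up in exchange for a shorter, radical-free end of the sequence.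

**Further compounds**

F1 | step 6 | racemic (6E)-6-{[benzyl(dimethyl)silyl]methylidene}-2,2-dimethyl-1-[2-(triethylsilyloxy)ethyl]cyclohexan-1-ol | C[Si](C)(Cc1ccccc1)/C=C1\CCCC(C)(C)C1(O)CCO[Si](CC)(CC)CC
F2 | step 6 | (1S,6E)-6-{[benzyl(dimethyl)silyl]methylidene}-2,2-dimethyl-1-[2-(triethylsilyloxy)ethyl]cyclohexan-1-ol | C[Si](C)(Cc1ccccc1)/C=C1\CCCC(C)(C)[C@@]1(O)CCO[Si](CC)(CC)CC
F3 | step 17 | tert-butyl{[(2R,3S)-3-hydroperoxy-2-methyl-5-{(2S,3S)-2-methyl-3-[(RA)methyl]oxiran-2-yl}pentyl]oxy}dimethylsilane | C[Si](C)(Cc1ccccc1)/C=C1\CCCC(C)(C)[C@@]1(O[Si](CC)(CC)CC)C[C@@H]1O[C@@]1(C)CC[C@@H]([C@H](C)CO[Si](C)(C)C(C)(C)C)OO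
F4 | step 20 | (2R,3R)-1-[tert-butyl(dimethyl)silyl]oxy-2,6-dimethyl-8-(RA)-6-(triethylsilylperoxy)octan-3-yl methanesulfonate, both C6 epimers | C[Si](C)(Cc1ccccc1)/C=C1\CCCC(C)(C)[C@@]1(O[Si](CC)(CC)CC)CCC(C)(OO[Si](CC)(CC)CC)CC[C@H]([C@H](C)CO[Si](C)(C)C(C)(C)C)OS(C)(=O)=O
F5 | step 20 | (2R,3R)-1-[tert-butyl(dimethyl)silyl]oxy-6-hydroperoxy-2,6-dimethyl-8-(RA)octan-3-yl methanesulfonate, both C6 epimers | C[Si](C)(Cc1ccccc1)/C=C1\CCCC(C)(C)[C@@]1(O[Si](CC)(CC)CC)CCC(C)(OO)CC[C@H]([C@H](C)CO[Si](C)(C)C(C)(C)C)OS(C)(=O)=O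
F6 | step 20 | tert-butyl{(2R)-2-[(3S,6S)-6-methyl-6-[2-(RA)ethyl]-1,2-dioxan-3-yl]propoxy}dimethylsilane | C[Si](C)(Cc1ccccc1)/C=C1\CCCC(C)(C)[C@@]1(O[Si](CC)(CC)CC)CC[C@]1(C)CC[C@@H]([C@H](C)CO[Si](C)(C)C(C)(C)C)OO1
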